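**Plan**

- Retrosynthesis: the C6–O ester bond is cut first (p-coumaric acid). The C6 carbinol and C5–H go back to a C5=C6 silyl enol ether. The cycloheptadiene is then cut at C1–C10, with C6–C8 re-formed, to a cis-1-silyloxy-1-cyclopentenyl-2-vinylcyclopropane. The cyclopropane is cut at C8–C6/C8–C7 (carbenoid tethered through the C4 oxygen) and the cyclopentene at C1=C5 (aldol).
- Enabling feature: in the seven-membered ring (C1, C5, C6, C7, C8, C9, C10) the C8=C9 alkene and the oxygen-bearing C6 flank the single CH2 (C7), a 1,4-diene with C6 at the enol-ether level. Together with quaternary C1 this is the imprint of a divinylcyclopropane rearrangement.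
- Forward order: cyclopentene (ozonolysis and aldol of (S)-terpinen-4-ol); cyclopropane together with a temporary δ-lactone; lactone turned into the vinyl group; seven-membered ring by the [3,3] shift; then ketone, diol and ester.
- Stereochemistry: C4 from the chiral pool. C6 and C8 of the cyclopropane from the C4–O tether, which also forces the two alkenyl groups cis and so avoids any enol-ether geometry problem. C1 from the cyclopropane by the stereospecific rearrangement. C5 by equilibration next to the ketone. C6 by hydroxyl-directed hydride delivery.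

Key step: step 12

Remark on numbering: atom numbers are those of the target skeleton. C1 is the ring-fusion carbon bearing the C15 methyl, C2 and C3 the cyclopentane CH2 groups, C4 the isopropyl carbinol, C5 the ring-fusion CH, C6 the ester carbon, C7 the CH2, C8(C14 methyl)=C9 the ring alkene, C10 the CH2 next to C1.

Assumption: (S)-(+)-terpinen-4-ol of high enantiomeric purity is taken as the commercial starting point; its enantiomeric purity is carried through unchanged.

**Route**

Step 1
Reactants: 1 (S)-terpinen-4-ol
Product: 3 (3S)-3-hydroxy-6-oxo-3-(propan-2-yl)heptanal, via ozonide 2 (not isolated)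
Conditions: O3, CH2Cl2, −78 °C; then PPh3, −78 → 23 °C
Reagents that add atoms: ozone, [O-][O+]=O
Why: Ozonolysis (Criegee cycloaddition–cycloreversion to the secondary ozonide 2) followed by phosphine reduction cleaves the only C=C bond to the methyl ketone and the aldehyde without touching the tertiary carbinol stereocentre.

Step 2
Reactants: 3 (3S)-3-hydroxy-6-oxo-3-(propan-2-yl)heptanal
Product: 5 (5R)-5-hydroxy-2-methyl-5-(propan-2-yl)cyclopent-1-ene-1-carbaldehyde, via aldol adduct 4 (not isolated)
Conditions: piperidine (cat.), AcOH (cat.), toluene, 80 °C, water removal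
Reagents that add atoms: none
Why: Amine–acid catalysed intramolecular aldol condensation in which the aldehyde enamine attacks the methyl ketone (five-membered ring, 5-enolexo) and aldol 4 dehydrates to the conjugated tetrasubstituted enal, the tertiary hydroxyl being too poor a leaving group to be lost competitively.

Step 3
Reactants: 5 (5R)-5-hydroxy-2-methyl-5-(propan-2-yl)cyclopent-1-ene-1-carbaldehyde
Product: 6 (1R)-2-(1-hydroxyethyl)-3-methyl-1-(propan-2-yl)cyclopent-2-en-1-ol (both carbinol epimers)
Conditions: MeMgBr (2.5 equiv), THF, −78 → 0 °C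
Reagents that add atoms: methylmagnesium bromide, C[Mg]Br
Why: Grignard 1,2-addition to the enal (the first equivalent deprotonates the tertiary hydroxyl and the fully substituted β-carbon blocks conjugate addition); the new carbinol centre is of no consequence because it is oxidised in step 4.

Step 4
Reactants: 6 (1R)-2-(1-hydroxyethyl)-3-methyl-1-(propan-2-yl)cyclopent-2-en-1-ol
Product: 7 1-[(5R)-5-hydroxy-2-methyl-5-(propan-2-yl)cyclopent-1-en-1-yl]ethan-1-one
Conditions: Dess–Martin periodinane, pyridine, CH2Cl2, 0 → 23 °C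
Reagents that add atoms: none
Why: Dess–Martin oxidation converts the secondary allylic alcohol into the methyl ketone (C6 with C7) and cannot oxidise the tertiary alcohol.

Step 5
Reactants: 7 1-[(5R)-5-hydroxy-2-methyl-5-(propan-2-yl)cyclopent-1-en-1-yl]ethan-1-one
Product: 8 (1R)-2-acetyl-3-methyl-1-(propan-2-yl)cyclopent-2-en-1-yl 3-oxobutanoate
Conditions: 2,2,6-trimethyl-4H-1,3-dioxin-4-one (1.5 equiv), xylene, 130 °C, acetone distilled off
Reagents that add atoms: 2,2,6-trimethyl-4H-1,3-dioxin-4-one, CC1=CC(=O)OC(C)(C)O1
Why: Acetoacetylation by acetylketene: the dioxinone loses acetone by thermal retro-[4+2] and the acylketene adds even to this hindered tertiary alcohol, while 130 °C should stay below the temperature at which allylic acetoacetates undergo Carroll rearrangement.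

Step 6
Reactants: 8 (1R)-2-acetyl-3-methyl-1-(propan-2-yl)cyclopent-2-en-1-yl 3-oxobutanoate
Product: 9 (1R)-2-acetyl-3-methyl-1-(propan-2-yl)cyclopent-2-en-1-yl 2-methyl-3-oxobutanoate (both α-epimers)
Conditions: MeI (1.1 equiv), K2CO3, acetone, 23 °C
Reagents that add atoms: iodomethane, CI
Why: C-Alkylation of the β-keto ester enolate (the only position acidic enough for K2CO3) installs the future C14 methyl; the new α-stereocentre is irrelevant because it becomes the diazo carbon.

Step 7
Reactants: 9 (1R)-2-acetyl-3-methyl-1-(propan-2-yl)cyclopent-2-en-1-yl 2-methyl-3-oxobutanoate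
Product: 10 (1R)-2-acetyl-3-methyl-1-(propan-2-yl)cyclopent-2-en-1-yl 2-diazopropanoate
Conditions: 4-acetamidobenzenesulfonyl azide, DBU, MeCN, 0 → 23 °C
Reagents that add atoms: 4-acetamidobenzenesulfonyl azide, CC(=O)Nc1ccc(cc1)S(=O)(=O)N=[N+]=[N-]
Why: Deacylative (Regitz) diazo transfer in which the α-substituted β-keto ester enolate adds to the sulfonyl azide and the adduct fragments with transfer of the acetyl group to the sulfonamide nitrogen, leaving the α-diazo ester.

Step 8
Reactants: 10 (1R)-2-acetyl-3-methyl-1-(propan-2-yl)cyclopent-2-en-1-yl 2-diazopropanoate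
Product: 11 (1R)-2-{1-[(tert-butyldimethylsilyl)oxy]ethenyl}-3-methyl-1-(propan-2-yl)cyclopent-2-en-1-yl 2-diazopropanoate
Conditions: TBSOTf, Et3N, CH2Cl2, −78 → 0 °C
Reagents that add atoms: tert-butyldimethylsilyl trifluoromethanesulfonate, CC(C)(C)[Si](C)(C)OS(=O)(=O)C(F)(F)F
Why: Soft enolisation (silyl triflate and amine) of the methyl ketone at its only α-carbon gives the 2-silyloxy-1,3-diene, which masks the carbonyl (otherwise a trap for the carbenoid) and creates the electron-rich C6=C7 bond; disubstituted α-diazo esters tolerate these conditions.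

Step 9
Reactants: 11 (1R)-2-{1-[(tert-butyldimethylsilyl)oxy]ethenyl}-3-methyl-1-(propan-2-yl)cyclopent-2-en-1-yl 2-diazopropanoate
Product: 12 tricyclic silyloxycyclopropane δ-lactone (lactone ring O4–C9(=O)–C8–C6–C5–C4 cis-fused at C6–C8 to the cyclopropane C6–C7–C8; OTBS on C6 and CH3 on C8; C4 R, C6 R, C8 S)
Conditions: Rh2(O2CCMe3)4 (dirhodium tetrapivalate, 1 mol %), CH2Cl2, −40 → 0 °C, slow addition of 11
Reagents that add atoms: none
Why: Intramolecular cyclopropanation by a rhodium carbenoid (bulky carboxylate ligands and low temperature to disfavour 1,2-hydride shift): the ester tether lets C8 reach only the C6=C7 enol ether through a six-membered lactone, the lactone forces C9 and C5 to be cis on the new cyclopropane, and delivery from the face of the C4 oxygen onto the extended siloxydiene, with the bulky silyloxy group turned away from the isopropyl group, should set C6 and C8 relative to C4 as required.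

Step 10
Reactants: 12 tricyclic silyloxycyclopropane δ-lactone
Product: 13 lactol (C9 hemiacetal of 12; both anomers)
Conditions: iBu2AlH (1.2 equiv), CH2Cl2, −78 °C; aq. KNaC4H4O6 work-up
Reagents that add atoms: none
Why: Partial reduction of a lactone with iBu2AlH, whose tetrahedral aluminium hemiacetal is stable at −78 °C and gives the lactol on work-up, while the silyl ether, the cyclopropane and the alkene are inert.

Step 11
Reactants: 13 lactol
Product: 15 (1R)-2-[(1S,2R)-1-[(tert-butyldimethylsilyl)oxy]-2-ethenyl-2-methylcyclopropyl]-3-methyl-1-(propan-2-yl)cyclopent-2-en-1-ol, via hydroxy aldehyde 14 (not isolated)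
Conditions: Ph3PCH3Br (3 equiv), KOtBu (2.8 equiv), THF, 0 → 40 °C
Reagents that add atoms: methyltriphenylphosphonium bromide, C[P+](c1ccccc1)(c1ccccc1)c1ccccc1.[Br-]
Why: Wittig methylenation of the aldehyde tautomer 14 of the lactol turns C9 into the vinyl group (C9=C10) with its cis relation to the cyclopentenyl group unchanged and frees the C4 hydroxyl; the silyl-protected cyclopropanol is stable to the ylide.

Step 12
Reactants: 15 (1R)-2-[(1S,2R)-1-[(tert-butyldimethylsilyl)oxy]-2-ethenyl-2-methylcyclopropyl]-3-methyl-1-(propan-2-yl)cyclopent-2-en-1-ol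
Product: 16 (3R,8aR)-4-[(tert-butyldimethylsilyl)oxy]-6,8a-dimethyl-3-(propan-2-yl)-1,2,3,5,8,8a-hexahydroazulen-3-ol
Conditions: degassed toluene, 110–130 °C, sealed base-washed tube
Reagents that add atoms: none
Why: Thermal divinylcyclopropane–cycloheptadiene (Cope) rearrangement, a concerted [3,3]-sigmatropic shift through a boat transition state in which the C1=C5 and C9=C10 π bonds both lie over the three-membered ring, so that C1–C10 forms while the C6–C8 cyclopropane bond breaks and ring strain is released; the closest known reaction type is the rearrangement of silyloxy-substituted cis-1,2-dialkenylcyclopropanes to cycloheptadienyl silyl enol ethers. The seven-membered ring (C1, C5, C6, C7, C8, C9, C10) closes by sigmatropic ring enlargement of the cyclopropane (the three-membered ring expanded by the four alkenyl carbons) and needs the cis relation of the two alkenyl groups that the lactone of 12 has fixed. The only new stereocentre, quaternary C1, is controlled by the C6/C8 configuration: in the single rotamer about C5–C6 that holds C1 over the cyclopropane, C8 and its vinyl group lie on the isopropyl face of the cyclopentene, so C10 bonds to that face and the C15 methyl ends up syn to the C4 hydroxyl. The selectivity the step needs is stereospecificity, that is rearrangement faster than homolytic cis/trans stereomutation of the donor-substituted cyclopropane, which the preset cis geometry and the absence of acid should secure; the alkenes emerge regiodefined as C8=C9 and as the C5=C6 silyl enol ether that masks the C6 ketone. Because the Z-methyl group (C15) on the cyclopentenyl terminus points into the boat, a temperature well above that of unhindered cases is expected to be required.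

Step 13
Reactants: 16 (3R,8aR)-4-[(tert-butyldimethylsilyl)oxy]-6,8a-dimethyl-3-(propan-2-yl)-1,2,3,5,8,8a-hexahydroazulen-3-ol
Product: 18 trans-fused (3R,3aR,8aR)-3-hydroxy-6,8a-dimethyl-3-(propan-2-yl)-2,3,3a,5,8,8a-hexahydroazulen-4(1H)-one, via cis-fused ketone 17 (not isolated)
Conditions: Bu4NF (1.1 equiv), AcOH (1.1 equiv), THF, 0 °C; then DBU (0.5 equiv), 23 °C
Reagents that add atoms: none
Why: Fluoride cleavage of the silyl enol ether and protonation give the β-hydroxy ketone, kinetic protonation from the less hindered hydroxyl/methyl face being expected to favour cis-fused 17, and mild base-mediated epimerisation through the enolate should funnel it to trans-fused 18, in which the C5–C6 bond is anti to the isopropyl group and the C4 hydroxyl can hydrogen-bond to the C6 carbonyl.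

Step 14
Reactants: 18 trans-fused (3R,3aR,8aR)-3-hydroxy-6,8a-dimethyl-3-(propan-2-yl)-2,3,3a,5,8,8a-hexahydroazulen-4(1H)-one
Product: 19 (3R,3aS,4S,8aR)-6,8a-dimethyl-3-(propan-2-yl)-1,2,3,3a,4,5,8,8a-octahydroazulene-3,4-diol (jaeschkeanadiol)
Conditions: Me4NBH(OAc)3 (5 equiv), MeCN/AcOH (1:1), −30 → 0 °C
Reagents that add atoms: none
Why: Hydroxyl-directed triacetoxyborohydride reduction (Evans–Saksena type) in which exchange of acetate for the C4 hydroxyl gives an alkoxyborohydride that delivers hydride internally to the face of C6 syn to the C4 oxygen, so the new C6 hydroxyl is anti (1,3-anti diol, 6α-OH); the free reagent does not reduce ketones intermolecularly.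

Step 15
Reactants: 20 (2E)-3-(4-hydroxyphenyl)prop-2-enoic acid (4-hydroxycinnamic acid)
Product: 22 (2E)-3-{4-[(tert-butyldimethylsilyl)oxy]phenyl}prop-2-enoic acid, via bis-silyl compound 21 (not isolated)
Conditions: TBSCl (2.4 equiv), imidazole, DMF, 23 °C; then THF/H2O/AcOH, 23 °C
Reagents that add atoms: tert-butyldimethylsilyl chloride, CC(C)(C)[Si](C)(C)Cl
Why: Silylation of both acidic groups followed by selective hydrolysis of the labile silyl ester leaves the phenol protected as its aryl silyl ether (protecting-group installation).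

Step 16
Reactants: 19 jaeschkeanadiol; 22 (2E)-3-{4-[(tert-butyldimethylsilyl)oxy]phenyl}prop-2-enoic acid
Product: 24 (3R,3aS,4S,8aR)-3-hydroxy-6,8a-dimethyl-3-(propan-2-yl)-1,2,3,3a,4,5,8,8a-octahydroazulen-4-yl (2E)-3-{4-[(tert-butyldimethylsilyl)oxy]phenyl}prop-2-enoate, via mixed anhydride 23 (not isolated)
Conditions: 22, 2,4,6-trichlorobenzoyl chloride, Et3N, THF, 23 °C; then 19, DMAP, toluene, 23 → 40 °C
Reagents that add atoms: none
Why: Yamaguchi esterification in which the mixed anhydride 23 acylates DMAP and then the secondary C6 hydroxyl, the tertiary C4 hydroxyl being too hindered to react; no stereocentre is touched.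

Step 17
Reactants: 24 silyl-protected ester
Product: 25 (3R,3aS,4S,8aR)-3-hydroxy-6,8a-dimethyl-3-(propan-2-yl)-1,2,3,3a,4,5,8,8a-octahydroazulen-4-yl (2E)-3-(4-hydroxyphenyl)prop-2-enoate (target)
Conditions: Bu4NF, AcOH, THF, 0 °C
Reagents that add atoms: none
Why: Fluoride-mediated cleavage of the aryl silyl ether (phenoxide is a good leaving group at silicon) under acetic acid buffering, which should keep the cinnamate ester and its E double bond intact.

**Compound list**

1 | (S)-terpinen-4-ol, (1S)-4-methyl-1-(propan-2-yl)cyclohex-3-en-1-ol | CC1=CC[C@](O)(C(C)C)CC1 | starting material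
2 | secondary ozonide of 1, 1-methyl-4-(propan-2-yl)-7,8,9-trioxabicyclo[4.2.1]nonan-4-ol (diastereomer mixture at the ozonide carbons) | CC12CC[C@@](O)(C(C)C)CC(OO1)O2 | intermediate
3 | (3S)-3-hydroxy-6-oxo-3-(propan-2-yl)heptanal | O=CC[C@](O)(C(C)C)CCC(C)=O | intermediate
4 | aldol adduct, 2,5-dihydroxy-2-methyl-5-(propan-2-yl)cyclopentane-1-carbaldehyde (C4 as in 3, other centres mixed) | CC1(O)CC[C@@](O)(C(C)C)C1C=O | intermediate
5 | (5R)-5-hydroxy-2-methyl-5-(propan-2-yl)cyclopent-1-ene-1-carbaldehyde | CC1=C(C=O)[C@](O)(C(C)C)CC1 | intermediate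
6 | (1R)-2-(1-hydroxyethyl)-3-methyl-1-(propan-2-yl)cyclopent-2-en-1-ol (both carbinol epimers) | CC1=C(C(C)O)[C@](O)(C(C)C)CC1 | intermediate
7 | 1-[(5R)-5-hydroxy-2-methyl-5-(propan-2-yl)cyclopent-1-en-1-yl]ethan-1-one | CC1=C(C(C)=O)[C@](O)(C(C)C)CC1 | intermediate
8 | (1R)-2-acetyl-3-methyl-1-(propan-2-yl)cyclopent-2-en-1-yl 3-oxobutanoate | CC1=C(C(C)=O)[C@](OC(=O)CC(C)=O)(C(C)C)CC1 | intermediate
9 | (1R)-2-acetyl-3-methyl-1-(propan-2-yl)cyclopent-2-en-1-yl 2-methyl-3-oxobutanoate (both α-epimers) | CC1=C(C(C)=O)[C@](OC(=O)C(C)C(C)=O)(C(C)C)CC1 | intermediate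
10 | (1R)-2-acetyl-3-methyl-1-(propan-2-yl)cyclopent-2-en-1-yl 2-diazopropanoate | CC1=C(C(C)=O)[C@](OC(=O)C(C)=[N+]=[N-])(C(C)C)CC1 | intermediate
11 | (1R)-2-{1-[(tert-butyldimethylsilyl)oxy]ethenyl}-3-methyl-1-(propan-2-yl)cyclopent-2-en-1-yl 2-diazopropanoate | CC1=C(C(=C)O[Si](C)(C)C(C)(C)C)[C@](OC(=O)C(C)=[N+]=[N-])(C(C)C)CC1 | intermediate
12 | tricyclic silyloxycyclopropane δ-lactone: cyclopentene C1=C5 fused at C4–C5 to the lactone O4–C9(=O)–C8–C6–C5–C4, which is cis-fused at C6–C8 to the cyclopropane C6–C7–C8; OTBS on C6, CH3 on C8; C4 R, C6 R, C8 S | CC1=C2[C@]3(O[Si](C)(C)C(C)(C)C)C[C@]3(C)C(=O)O[C@@]2(C(C)C)CC1 | intermediate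
13 | lactol of 12 (C9 hemiacetal, both anomers) | CC1=C2[C@]3(O[Si](C)(C)C(C)(C)C)C[C@]3(C)C(O)O[C@@]2(C(C)C)CC1 | intermediate
14 | ring-opened hydroxy aldehyde, (1S,2R)-2-[(tert-butyldimethylsilyl)oxy]-2-[(5R)-5-hydroxy-2-methyl-5-(propan-2-yl)cyclopent-1-en-1-yl]-1-methylcyclopropane-1-carbaldehyde | O=C[C@@]1(C)C[C@@]1(O[Si](C)(C)C(C)(C)C)C1=C(C)CC[C@@]1(O)C(C)C | intermediate
15 | (1R)-2-[(1S,2R)-1-[(tert-butyldimethylsilyl)oxy]-2-ethenyl-2-methylcyclopropyl]-3-methyl-1-(propan-2-yl)cyclopent-2-en-1-ol (cyclopentenyl and vinyl cis) | C=C[C@@]1(C)C[C@@]1(O[Si](C)(C)C(C)(C)C)C1=C(C)CC[C@@]1(O)C(C)C | intermediate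
16 | (3R,8aR)-4-[(tert-butyldimethylsilyl)oxy]-6,8a-dimethyl-3-(propan-2-yl)-1,2,3,5,8,8a-hexahydroazulen-3-ol | CC1=CC[C@@]2(C)CC[C@@](O)(C(C)C)C2=C(O[Si](C)(C)C(C)(C)C)C1 | intermediate
17 | cis-fused (3R,3aS,8aR)-3-hydroxy-6,8a-dimethyl-3-(propan-2-yl)-2,3,3a,5,8,8a-hexahydroazulen-4(1H)-one | CC1=CC[C@@]2(C)CC[C@@](O)(C(C)C)[C@H]2C(=O)C1 | intermediate
18 | trans-fused (3R,3aR,8aR)-3-hydroxy-6,8a-dimethyl-3-(propan-2-yl)-2,3,3a,5,8,8a-hexahydroazulen-4(1H)-one | CC1=CC[C@@]2(C)CC[C@@](O)(C(C)C)[C@@H]2C(=O)C1 | intermediate
19 | (3R,3aS,4S,8aR)-6,8a-dimethyl-3-(propan-2-yl)-1,2,3,3a,4,5,8,8a-octahydroazulene-3,4-diol (jaeschkeanadiol) | CC1=CC[C@@]2(C)CC[C@@](O)(C(C)C)[C@@H]2[C@@H](O)C1 | intermediate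
20 | (2E)-3-(4-hydroxyphenyl)prop-2-enoic acid (4-hydroxycinnamic acid) | O=C(O)/C=C/c1ccc(O)cc1 | starting material
21 | tert-butyldimethylsilyl (2E)-3-{4-[(tert-butyldimethylsilyl)oxy]phenyl}prop-2-enoate | CC(C)(C)[Si](C)(C)OC(=O)/C=C/c1ccc(O[Si](C)(C)C(C)(C)C)cc1 | intermediate
22 | (2E)-3-{4-[(tert-butyldimethylsilyl)oxy]phenyl}prop-2-enoic acid | O=C(O)/C=C/c1ccc(O[Si](C)(C)C(C)(C)C)cc1 | intermediate
23 | mixed anhydride of 22 with 2,4,6-trichlorobenzoic acid | O=C(/C=C/c1ccc(O[Si](C)(C)C(C)(C)C)cc1)OC(=O)c1c(Cl)cc(Cl)cc1Cl | intermediate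
24 | (3R,3aS,4S,8aR)-3-hydroxy-6,8a-dimethyl-3-(propan-2-yl)-1,2,3,3a,4,5,8,8a-octahydroazulen-4-yl (2E)-3-{4-[(tert-butyldimethylsilyl)oxy]phenyl}prop-2-enoate | CC1=CC[C@@]2(C)CC[C@@](O)(C(C)C)[C@@H]2[C@@H](OC(=O)/C=C/c2ccc(O[Si](C)(C)C(C)(C)C)cc2)C1 | intermediate
25 | (3R,3aS,4S,8aR)-3-hydroxy-6,8a-dimethyl-3-(propan-2-yl)-1,2,3,3a,4,5,8,8a-octahydroazulen-4-yl (2E)-3-(4-hydroxyphenyl)prop-2-enoate | CC1=CC[C@@]2(C)CC[C@@](O)(C(C)C)[C@@H]2[C@@H](OC(=O)/C=C/c2ccc(O)cc2)C1 | target

**Step count and risks**

Total steps: 17. Longest linear sequence: 16 (steps 1–14, 16 and 17; step 15 is a one-step side branch).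

Step 9 (most likely to fail). The α-methyl rhodium carbenoid may undergo 1,2-hydride shift to the acrylate ester, or insert into a C–H bond near the ester oxygen, before it reaches the enol ether. The diene may also react from its other rotamer and give the lactone epimeric at C6 and C8. The fallback makes the cyclopropane intermolecularly, setting out from enal 5 and coming back at 15. Addition of CH3CH=CHCH2MgCl (from 1-chlorobut-2-ene and Mg, attack through the γ-carbon) gives homoallylic alcohol F1. Dess–Martin oxidation gives β,γ-unsaturated ketone F2. TBSOTf/Et3N gives silyl dienol ether F3, of which the isomer with the silyloxy group cis to the methyl group is needed and would be separated from its geometric isomer if both form. Hydroxyl-directed Simmons–Smith cyclopropanation (Et2Zn, CH2I2) of the enol-ether double bond then gives 15. This path is shorter but leaves enol-ether geometry and facial selectivity to substrate control.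

Step 12. The rearrangement may be too slow because the Z-methyl group points into the boat. Homolytic opening of the donor-substituted cyclopropane could then compete, with loss of the cis geometry and of the C6/C8 configuration and hence of the C1 configuration; silyl transfer to the C4 hydroxyl is a further possibility. The fallback is the charge-accelerated variant, setting out from 15 and coming back at 18. Buffered Bu4NF/AcOH at low temperature removes the silyl group to give cyclopropanol F4. Its potassium alkoxide (KH, 18-crown-6, THF, −20 → 0 °C) should undergo the anion-accelerated [3,3] shift, the alkoxide sitting on the breaking bond as in an anionic oxy-Cope rearrangement, well below the thermal temperature. This gives the C5=C6 enolate directly; protonation gives the 17/18 mixture, which is equilibrated with DBU as in step 13 to 18.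

Step 13. Base-mediated epimerisation at C5 may be accompanied by retro-aldol cleavage or loss of water from the β-hydroxy ketone, or may stop at an unfavourable cis/trans ratio. The fallback replaces the thermodynamic funnel by kinetic selection in the reduction, setting out from 16 and coming back at 19. The mixture of 17 and 18 from buffered fluoride cleavage of 16 is taken directly into the Me4NBH(OAc)3 reduction. Only 18, whose hydroxyl is syn to the C6 carbonyl, can bind boron and receive hydride internally, so 19 is formed selectively. Unreacted 17 is re-equilibrated by acid-catalysed enolisation in the AcOH medium, where no alkoxide or enolate is present, and recycled. No compound outside the list is made (F0).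

**Further compounds**

F1 | step 9 | (1R)-2-(1-hydroxy-2-methylbut-3-en-1-yl)-3-methyl-1-(propan-2-yl)cyclopent-2-en-1-ol (diastereomer mixture) | CC1=C(C(O)C(C)C=C)[C@](O)(C(C)C)CC1
F2 | step 9 | 1-[(5R)-5-hydroxy-2-methyl-5-(propan-2-yl)cyclopent-1-en-1-yl]-2-methylbut-3-en-1-one | CC1=C(C(=O)C(C)C=C)[C@](O)(C(C)C)CC1
F3 | step 9 | (1R)-2-{(1E)-1-[(tert-butyldimethylsilyl)oxy]-2-methylbuta-1,3-dien-1-yl}-3-methyl-1-(propan-2-yl)cyclopent-2-en-1-ol | C=C/C(C)=C(\C1=C(C)CC[C@@]1(O)C(C)C)O[Si](C)(C)C(C)(C)C
F4 | step 12 | (1R)-2-[(1S,2R)-2-ethenyl-1-hydroxy-2-methylcyclopropyl]-3-methyl-1-(propan-2-yl)cyclopent-2-en-1-ol | C=C[C@@]1(C)C[C@@]1(O)C1=C(C)CC[C@@]1(O)C(C)C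
F0 | step 13 | none | none
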